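**Retrosynthetic overview**

- The route rests on the 2,5-disubstituted 1H-pyrrole ring: N1, C5 and the CH2OH carbon are the N–Cα–Cβ unit of serine after loss of CO2, C2 with its exocyclic ketone is the CHO carbon of a 2-oxoaldehyde, and only the unsubstituted C3–C4 pair must be added.
- Pyrrole 12 ⇒ 3,4-bis(phenylsulfonyl)pyrrolidine 10 by two losses of benzenesulfinic acid, so the C3–C4 unit is (E)-1,2-bis(phenylsulfonyl)ethene used as an acetylene equivalent.
- Pyrrolidine 10 ⇒ L-serine + 17-methyl-2-oxooctadecanal + the bis-sulfonyl ethene through a decarboxylative N–H azomethine ylide [3+2] cycloaddition, forming N1–C2, C2–C3 and C4–C5.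
- 2-Oxoaldehyde 4 ⇒ diazoketone 3 ⇒ acid chloride 2 ⇒ 16-methylheptadecanoic acid 1.
- Ring order: the only ring is closed as a pyrrolidine in step 4 and aromatised in step 5.

Key step: step 4

Remark: the target has no stereocentre, so no enantiomer has to be secured. The serine centre and the four ring centres of the cycloadduct are lost by design, and pure 16-methylheptadecanoic acid is taken as a purchasable iso-fatty acid.

**Route**

Step 1
Reactants: 1 16-methylheptadecanoic acid
Product: 2 16-methylheptadecanoyl chloride
Conditions: (COCl)2 (1.5 equiv), DMF (cat.), CH2Cl2, 0 °C → rt; evaporate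
Reagents that add atoms: oxalyl chloride, O=C(Cl)C(Cl)=O
Why: DMF-catalysed (Vilsmeier-type) chlorination of a saturated fatty acid with oxalyl chloride is general, and the by-products are gases, so the crude acid chloride can be used directly.

Step 2
Reactants: 2 16-methylheptadecanoyl chloride
Product: 3 1-diazo-17-methyloctadecan-2-one
Conditions: TMSCHN2 (2.0 equiv, hexanes), THF/MeCN 1:1, 0 °C → rt; concentrate, short SiO2 column
Reagents that add atoms: trimethylsilyldiazomethane, C[Si](C)(C)C=[N+]=[N-]
Why: C-acylation of a diazoalkane by an acid chloride (the diazoketone stage of the Arndt–Eistert sequence, silyl variant) should give the terminal diazoketone, the silyl group leaving as chlorotrimethylsilane.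

Step 3
Reactants: 3 1-diazo-17-methyloctadecan-2-one
Product: 4 17-methyl-2-oxooctadecanal
Conditions: dimethyldioxirane (1.2 equiv, ca. 0.07 M in acetone), acetone, 0 °C → rt; evaporate, use at once
Reagents that add atoms: dimethyldioxirane, CC1(C)OO1
Why: Dioxirane oxidation of an α-diazoketone (electrophilic oxygen transfer to the diazo carbon, then loss of N2) should give the 2-oxoaldehyde under neutral anhydrous conditions with acetone as the only by-product, and is much faster than any hydroxylation of the tertiary C–H at the iso-branch.

Step 4
Reactants: 4 17-methyl-2-oxooctadecanal; 5 L-serine; 6 (E)-1,2-bis(phenylsulfonyl)ethene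
Product: 10 1-[5-(hydroxymethyl)-3,4-bis(phenylsulfonyl)pyrrolidin-2-yl]-16-methylheptadecan-1-one (mixture of ring diastereomers), via imine acid 7 (not isolated), via oxazolidin-5-one 8 (not isolated), via azomethine ylide 9 (not isolated)
Conditions: 5 (1.2 equiv), 4 Å MS, amine-free DMF/toluene 1:1, rt → 40 °C until 5 has dissolved; then 6 (1.5 equiv), 80 °C, Ar
Reagents that add atoms: none
Why: The amino group of 5 should condense at the aldehyde carbon of 4 to give imine 7 (forming N1–C2), whose carboxylate closes onto the C=N carbon to give oxazolidin-5-one 8, and thermal loss of CO2 from 8 gives the N–H azomethine ylide 9, stabilised at C2 by the ketone. This is the known decarboxylative generation of azomethine ylides from α-amino acids and 1,2-dicarbonyl compounds (the intermediate of the Strecker degradation), followed by 1,3-dipolar cycloaddition to an electron-poor alkene. The pyrrolidine ring is closed by an intermolecular, concerted, suprafacial [3+2] cycloaddition that forms C2–C3 and C4–C5 together. Four ring stereocentres arise (the sulfonyl groups trans, as dictated by the E-alkene, with C2 and C5 uncontrolled) while the serine centre disappears in 9, and none needs control because step 5 removes them all. The step needs condensation at CHO instead of the ketone, which the much higher electrophilicity of the aldehyde carbon secures, and trapping of 9 before 1,2-proton shift and hydrolysis, which the excess of a doubly activated dipolarophile, added before CO2 loss begins, should secure. Regiochemistry is not an issue because 6 is symmetrical.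

Step 5
Reactants: 10 1-[5-(hydroxymethyl)-3,4-bis(phenylsulfonyl)pyrrolidin-2-yl]-16-methylheptadecan-1-one
Product: 12 1-[5-(hydroxymethyl)-1H-pyrrol-2-yl]-16-methylheptadecan-1-one (target), via monosulfonyl dihydropyrrole 11 (not isolated)
Conditions: DBU (3 equiv), THF, rt → 50 °C, Ar; pH 7 phosphate buffer work-up (no acid)
Reagents that add atoms: none
Why: Two base-induced E1cB eliminations of benzenesulfinate (the known use of a 1,2-bis-sulfonyl ethene adduct as an acetylene equivalent) should occur, DBU first removing the ketone-activated C2–H to expel the C3 sulfinate and give enaminone 11, whose C4 sulfinate is then allylic and leaves with the C5 hydrogen under the driving force of pyrrole aromaticity, with no redox step and the free hydroxymethyl group untouched.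

**Compound list**

1 | 16-methylheptadecanoic acid | CC(C)CCCCCCCCCCCCCCC(=O)O | starting material
2 | 16-methylheptadecanoyl chloride | CC(C)CCCCCCCCCCCCCCC(=O)Cl | intermediate
3 | 1-diazo-17-methyloctadecan-2-one | CC(C)CCCCCCCCCCCCCCC(=O)C=[N+]=[N-] | intermediate
4 | 17-methyl-2-oxooctadecanal | CC(C)CCCCCCCCCCCCCCC(=O)C=O | intermediate
5 | L-serine, (S)-2-amino-3-hydroxypropanoic acid | N[C@@H](CO)C(=O)O | starting material
6 | (E)-1,2-bis(phenylsulfonyl)ethene | O=S(=O)(/C=C/S(=O)(=O)c1ccccc1)c1ccccc1 | starting material
7 | (2S)-3-hydroxy-2-[(17-methyl-2-oxooctadecylidene)amino]propanoic acid (imine acid) | CC(C)CCCCCCCCCCCCCCC(=O)C=N[C@@H](CO)C(=O)O | intermediate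
8 | (4S)-4-(hydroxymethyl)-2-(16-methylheptadecanoyl)-1,3-oxazolidin-5-one (C2 epimers) | CC(C)CCCCCCCCCCCCCCC(=O)C1N[C@@H](CO)C(=O)O1 | intermediate
9 | N–H azomethine ylide from 8 after loss of CO2 (ketone-stabilised 1,3-dipole) | CC(C)CCCCCCCCCCCCCCC(=O)[CH-][NH+]=CCO | intermediate
10 | 1-[5-(hydroxymethyl)-3,4-bis(phenylsulfonyl)pyrrolidin-2-yl]-16-methylheptadecan-1-one (diastereomer mixture) | CC(C)CCCCCCCCCCCCCCC(=O)C1NC(CO)C(S(=O)(=O)c2ccccc2)C1S(=O)(=O)c1ccccc1 | intermediate
11 | 1-[5-(hydroxymethyl)-4-(phenylsulfonyl)-4,5-dihydro-1H-pyrrol-2-yl]-16-methylheptadecan-1-one | CC(C)CCCCCCCCCCCCCCC(=O)C1=CC(S(=O)(=O)c2ccccc2)C(CO)N1 | intermediate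
12 | 1-[5-(hydroxymethyl)-1H-pyrrol-2-yl]-16-methylheptadecan-1-one | CC(C)CCCCCCCCCCCCCCC(=O)c1ccc(CO)[nH]1 | target

**Step count**

Total steps: 5. Longest linear sequence: 5 (1 → 2 → 3 → 4 → 10 → 12); 5 and 6 enter at step 4.

**Steps most likely to fail**

Step 4. The ylide 9 may undergo 1,2-proton shift and hydrolysis (Strecker degradation) faster than it is trapped. Free amine (serine, or the N–H of the cycloadduct) may also be consumed by conjugate addition–elimination on 6, or the serine hydroxyl may hold the imine back as an oxazolidine. The fallback is known pyrrole chemistry without a cycloaddition and sets out from acid chloride 2. C-acylation of pyrrolylmagnesium bromide (pyrrole, EtMgBr, Et2O/toluene, −40 °C → 0 °C) should give 16-methyl-1-(1H-pyrrol-2-yl)heptadecan-1-one F1. Vilsmeier–Haack formylation (POCl3, DMF, 1,2-dichloroethane, then aq. NaOAc) at the free α-position should give 5-(16-methylheptadecanoyl)-1H-pyrrole-2-carbaldehyde F2, any 4-formyl isomer being removed by chromatography. NaBH4 in MeOH/THF at 0 °C should then reduce the formyl group ahead of the vinylogous-amide ketone, and the fallback comes back to the route at the target 12.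

Step 5. After the first elimination the enaminone 11 is stabilised, so the second sulfinate loss may stall, or adventitious oxidation may aromatise the ring with one sulfonyl group still in place. The fallback removes the sulfonyl groups reductively and sets out from 10. Buffered sodium amalgam (6% Na(Hg), NaH2PO4, MeOH/THF, −20 °C) should bring about reductive elimination of the vicinal bis-sulfone, which accepts electrons far more readily than the dialkyl ketone, to give 1-[5-(hydroxymethyl)-2,5-dihydro-1H-pyrrol-2-yl]-16-methylheptadecan-1-one F3. Dehydrogenation of this 3-pyrroline with DDQ (1 equiv, dioxane, rt) comes back to the route at the target 12.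

Step 3. Over-oxidation beyond the aldehyde stage, or hydration and self-condensation of the 2-oxoaldehyde during handling, may reduce the amount of reactive dicarbonyl delivered to step 4. The fallback is the Kornblum nitrate-ester synthesis of glyoxals and sets out from diazoketone 3. HBr (48% aq., Et2O, 0 °C) should give 1-bromo-17-methyloctadecan-2-one F4, and AgNO3 in MeCN should convert it to 17-methyl-2-oxooctadecyl nitrate F5. NaOAc in DMSO at rt should then eliminate nitrite, and the fallback comes back to the route at 4.

**Further compounds**

F1 | step 4 | 16-methyl-1-(1H-pyrrol-2-yl)heptadecan-1-one | CC(C)CCCCCCCCCCCCCCC(=O)c1ccc[nH]1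
F2 | step 4 | 5-(16-methylheptadecanoyl)-1H-pyrrole-2-carbaldehyde | CC(C)CCCCCCCCCCCCCCC(=O)c1ccc(C=O)[nH]1
F3 | step 5 | 1-[5-(hydroxymethyl)-2,5-dihydro-1H-pyrrol-2-yl]-16-methylheptadecan-1-one | CC(C)CCCCCCCCCCCCCCC(=O)C1NC(CO)C=C1
F4 | step 3 | 1-bromo-17-methyloctadecan-2-one | CC(C)CCCCCCCCCCCCCCC(=O)CBr
F5 | step 3 | 17-methyl-2-oxooctadecyl nitrate | CC(C)CCCCCCCCCCCCCCC(=O)CO[N+](=O)[O-]
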